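**Assumption:** the SMILES is read as the all-trans (2R,3S,4S,5R) isomer and taken to be (+)-neoolivil; (R)-4-benzyl-2-oxazolidinone, succinyl chloride and O-benzylvanillin are bought. The route is a design that has not been run; the endgame (dilactone → THF diester → diol) follows the classical racemic chemistry of this skeleton.

## Retrosynthetic overview

1. Target ⇐ debenzylation and ester reduction of the all-trans dimethyl 2,5-diaryl-tetrahydrofuran-3,4-dicarboxylate.
2. THF diester ⇐ acid-mediated rearrangement (C7–O–C7' ether formation via benzylic cations) of the cis-fused 3,6-diaryl-furo[3,4-c]furan-1,4-dione (dilactone).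
3. Dilactone ⇐ double lactonisation, with loss of both auxiliaries, of a C2-symmetric bis-syn-aldol adduct.
4. Bis-aldol ⇐ two-directional Evans aldol of succinyl bis[(R)-4-benzyloxazolidinone] with two O-benzylvanillin units (forms C7–C8 and C7'–C8', sets C8/C8').
5. Ring order: the two γ-lactones first (temporary), then the single tetrahydrofuran at their expense.

## Route

**Step 1**
Reactants: 1, (R)-4-benzyl-1,3-oxazolidin-2-one (2 equiv); 2, succinyl chloride
Product: 3, 1,4-bis[(4R)-4-benzyl-2-oxo-1,3-oxazolidin-3-yl]butane-1,4-dione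
Conditions: n-BuLi (2.05 equiv), THF, −78 °C; then 2 (1.0 equiv), −78 → 0 °C
Reagents that add atoms: none
Why: N-acylation of the lithiated Evans oxazolidinone by the bis-acid chloride puts the same (R)-auxiliary on both ends of the C4 unit, so both later aldol events are controlled identically; no stereocenter is formed.

**Step 2**
Reactants: 3; 4, 4-(benzyloxy)-3-methoxybenzaldehyde (2.5 equiv)
Product: 5, (2R,3R)-1,4-bis[(4R)-4-benzyl-2-oxo-1,3-oxazolidin-3-yl]-2,3-bis{(R)-[4-(benzyloxy)-3-methoxyphenyl](hydroxy)methyl}butane-1,4-dione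
Conditions: Bu2BOTf (2.5 equiv), i-Pr2NEt (3 equiv), CH2Cl2, 0 °C; 4, −78 → 0 °C; pH 7 buffer, MeOH, 30% H2O2, 0 °C
Reagents that add atoms: none
Why: Double Evans syn-aldol in which each Z-dibutylboron enolate adds through a Zimmerman–Traxler chair on the face anti to the auxiliary benzyl group, so the (R)-auxiliary sets both succinyl carbons R and both carbinols R (syn), and a single mismatched event gives a separable diastereomer, not the enantiomer.

**Step 3**
Reactants: 5
Product: 6, (3R,3aR,6R,6aR)-3,6-bis[4-(benzyloxy)-3-methoxyphenyl]tetrahydro-1H,4H-furo[3,4-c]furan-1,4-dione (cis-fused, aryls exo), plus 2 equiv of recovered 1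
Conditions: DMAP (0.2 equiv), Et3N, CH2Cl2, rt
Reagents that add atoms: none
Why: Each benzylic hydroxyl is γ to the other imide carbonyl, so intramolecular transacylation (5-exo lactonisation) expels both oxazolidinones and gives the cis-fused bislactone, which only the R,R (dl) succinate core can form, without touching any stereocenter.

**Step 4**
Reactants: 6
Product: 7, dimethyl (2R,3R,4R,5R)-2,5-bis[4-(benzyloxy)-3-methoxyphenyl]oxolane-3,4-dicarboxylate (all-trans)
Conditions: HCl (ca. 2 M, from AcCl), MeOH, reflux
Reagents that add atoms: methanol, CO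
Why: Acid-mediated dilactone-to-tetrahydrofuran rearrangement in which methanolysis and ionisation of the p-alkoxybenzylic C–O bonds give cations trapped by the other benzylic oxygen (SN1 cyclo-etherification) while the carboxyls become methyl esters; the former ring-fusion carbons are untouched and emerge trans, and reversible ionisation places both aryls trans to their neighbours (thermodynamic all-trans).

**Step 5**
Reactants: 7
Product: 8, {(2R,3S,4S,5R)-2,5-bis[4-(benzyloxy)-3-methoxyphenyl]oxolane-3,4-diyl}dimethanol
Conditions: LiAlH4, THF, 0 °C → rt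
Reagents that add atoms: none
Why: Hydride reduction of both esters to primary alcohols with no stereocenter involved (the C3/C4 labels change from R to S only because CH2OH ranks below C2).

**Step 6**
Reactants: 8
Product: 9, (+)-neoolivil, [(2R,3S,4S,5R)-2,5-bis(4-hydroxy-3-methoxyphenyl)oxolane-3,4-diyl]dimethanol
Conditions: H2 (1 atm), 10% Pd/C, EtOAc–MeOH, rt, stopped at full conversion
Reagents that add atoms: none
Why: Catalytic hydrogenolysis cleaves the two aryl benzyl ethers much faster than the cyclic dibenzylic ether, freeing both phenols without affecting the four stereocenters.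

## Compound list

1 | (R)-4-benzyl-1,3-oxazolidin-2-one | O=C1N[C@H](Cc2ccccc2)CO1 | starting material
2 | succinyl chloride | ClC(=O)CCC(=O)Cl | starting material
3 | 1,4-bis[(4R)-4-benzyl-2-oxooxazolidin-3-yl]butane-1,4-dione | O=C(CCC(=O)N1[C@H](Cc2ccccc2)COC1=O)N1[C@H](Cc2ccccc2)COC1=O | intermediate
4 | 4-(benzyloxy)-3-methoxybenzaldehyde | COc1cc(C=O)ccc1OCc1ccccc1 | starting material
5 | (2R,3R)-bis-syn-aldol bis-imide, carbinols R | COc1cc(ccc1OCc1ccccc1)[C@H](O)[C@H](C(=O)N1[C@H](Cc2ccccc2)COC1=O)[C@@H](C(=O)N1[C@H](Cc2ccccc2)COC1=O)[C@@H](O)c1ccc(OCc2ccccc2)c(OC)c1 | intermediate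
6 | (3R,3aR,6R,6aR)-3,6-bis[4-(benzyloxy)-3-methoxyphenyl]tetrahydrofuro[3,4-c]furan-1,4-dione | O=C1O[C@@H](c2ccc(OCc3ccccc3)c(OC)c2)[C@@H]2C(=O)O[C@@H](c3ccc(OCc4ccccc4)c(OC)c3)[C@H]12 | intermediate
7 | dimethyl (2R,3R,4R,5R)-2,5-bis[4-(benzyloxy)-3-methoxyphenyl]oxolane-3,4-dicarboxylate | COc1cc(ccc1OCc1ccccc1)[C@@H]1O[C@@H](c2ccc(OCc3ccccc3)c(OC)c2)[C@H](C(=O)OC)[C@H]1C(=O)OC | intermediate
8 | {(2R,3S,4S,5R)-2,5-bis[4-(benzyloxy)-3-methoxyphenyl]oxolane-3,4-diyl}dimethanol | COc1cc(ccc1OCc1ccccc1)[C@@H]1O[C@@H](c2ccc(OCc3ccccc3)c(OC)c2)[C@H](CO)[C@H]1CO | intermediate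
9 | (+)-neoolivil | COc1cc([C@@H]2O[C@@H](c3ccc(O)c(OC)c3)[C@H](CO)[C@H]2CO)ccc1O | target

## Summary

Total steps: 6. Longest linear sequence: 6 (1/2 → 3 → 5 → 6 → 7 → 8 → 9).

Steps most likely to fail, with fallbacks:

1. **Step 2 (double boron aldol on the succinyl bis-imide).** I know of no direct precedent for enolising and reacting both ends in one pot; the single aldol on succinate mono-imides is standard. Fallback: drop the two-directional plan for a linear one (about 10 steps). A single Evans syn-aldol of 4-benzyl-3-(4-methoxy-4-oxobutanoyl)oxazolidin-2-one (the enantiomer that delivers the configuration drawn for 9) with 4 gives the trans-aryl-paraconate lactone. Convert CO–Xc to CH2OTBS, hydroxymethylate the lactone enolate trans, add the aryllithium from 4-benzyloxy-3-methoxybromobenzene to the lactone carbonyl, and reduce the lactol with Et3SiH/BF3·OEt2 to the all-trans THF.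

2. **Step 4 (cationic dilactone → THF rearrangement).** Risks are Friedel–Crafts closure to an aryltetralin, benzylic methyl ethers, or incomplete equilibration to all-trans. Fallback: close the ring at the alcohol oxidation level. Reduce 6 (or 5, with LiBH4) to the tetraol, silylate the two primary hydroxyls (TBSCl, imidazole), cyclise the bis-benzylic 1,4-diol (BF3·OEt2 or MsCl/Et3N, thermodynamic all-trans), then TBAF and H2/Pd–C.

3. **Step 6 (hydrogenolysis).** The electron-rich dibenzylic THF C–O bonds could also be cleaved. Fallback: change the protecting-group strategy by using 3-methoxy-4-(methoxymethoxy)benzaldehyde in Step 2. The MOM ethers are lost in the HCl/MeOH step to give the free-phenol diester, and LiAlH4 reduction becomes the final step with no hydrogenation.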